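The slow part of your flask is the way out of Z, with a half-life of 1.4 min by the step to G, longer than the 0.058 min in which E turns into X, so a quick number has to start there.

| setting | teal | blue |
|---|---|---|
| Z | 0.38 M | 0.38 M |
| E | 0.570 M | 0.850 M |
| time | 3.0 min | 3.0 min |

    Z → G (k1 = 0.0085 s⁻¹)
    E → X (k2 = 0.20 s⁻¹)
    G + X → G.X (k3 = 0.039 M⁻¹ s⁻¹)
    Z ⇌ J (K4 = 0.38, k4 = 0.031 s⁻¹)

- which of these there is most of at the end, counted by the Z in it, teal (G.X / Z / G)
- which of these there is most of at the end, counted by the Z in it, blue (G.X / Z / G)
- final amount of the leader among these, as a percentage of the Z charged, in teal
- final amount of the leader among these, as a percentage of the Z charged, in blue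

Z and J exchange with a relaxation half-life of 0.103 min, far shorter than that, so I treat them as one pool in pre-equilibrium, with c(J) at 0.38 times c(Z). The step to G draws on the Z part of this pool, so the pool falls first-order, and the quantity to carry is its drain constant, the rate constant of the step to G divided by one plus the equilibrium constant, 0.370 min⁻¹. Integrated over 3.0 min, in teal and blue alike, it leaves 23.9% of the charge as Z and sends 67.0% through G. X then catches G in a pseudo-first-order step; taking c(X) as its charge less half of what that share could consume, the capture constant is 1.04 min⁻¹ in teal and 1.69 min⁻¹ in blue. The closed form for two first-order steps in series then gives me G.X at 51.2% in teal and 57.9% in blue, ahead of Z in each.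

Your forecast has G.X at 51% in teal and G.X at 57% in blue, in its words “G.X leads in both runs”; it stands level with mine in teal and lower in blue.

The simulation gives G.X at 50.9% in teal and G.X at 57.4% in blue, with Z at 23.4% in teal and 23.4% in blue.

G.X and G together come to 67.0% in teal and 67.0% in blue, the share the drain constant sent through G, and within that share G stands at 16.1% in teal against 9.60% in blue. The main reason for the gap between the two flasks is the difference in concentration of E: with that difference taken away, blue ends with G.X at 50.9% rather than 57.4%.

For blue stopped at 80 s, the drain constant gives Z 44.2% and 38.9% passed through G, so G.X, a part of that share, should trail Z. The computed flask has Z in the lead at 42.8%, with G.X at 26.6%.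

Its constants were set for the occasion.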